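- The equilibrium constants of the steps below multiply out; the steps carry substrate to target and return the catalyst unchanged:

    catalyst intermediate B ⇌ free catalyst + target (K1 = 0.0084 M, k1 = 0.16 /min)
    substrate + free catalyst ⇌ catalyst intermediate A (K2 = 19 /M, k2 = 250 /M/min)
    catalyst intermediate A ⇌ catalyst intermediate B (K3 = 67, k3 = 1.7 /min)
substrate 24 mM; free catalyst 15 mol%; time 6.0 d
- which holds at 6.0 d: what has brought the reaction to rest, or that it has not come to rest (no working catalyst is left / it is still moving / forward and back rates have come level / all of the substrate has reacted)
- target at 6.0 d, in percent of the substrate charged
- catalyst intermediate B at 6.0 d, in percent of the substrate charged
- amount of target if the flask were left three thousand times as long, in percent of the substrate charged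
- the reaction counts as stopped when no species that holds the substrate changes by six tenths of a point or more over the second half of the time
- run time (flask): 6.0 d

- Their product, 10.7, is the overall constant, the ratio of unbound target to unbound substrate once forward and back rates stand level in each step.
- I first ask whether the flask gets there. Among the forward steps, with binding taken at the starting substrate, release of target from intermediate B has the smallest constant, so I take it as the slow step; with the catalyst sitting as B, the substrate charge turns over in about 41.7 min.
- The run of 6.0 d is far longer than that, so I expect thermodynamic control and no change on longer waiting.
- The overall constant puts 91.4% of whatever the catalyst does not hold into target.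
- One number is not enough: the catalyst charge is 15 mol% of the substrate, and intermediate B holds target material.
- Intermediate A stands below B by the factor 67, so I drop it. With target near that first share, B over free catalyst is 2.61, which places 72.3% of the catalyst in B.
- My reckoning therefore gives B 10.8% and target 81.5%, now and after the long wait. B runs high, since I fed it the larger target.
- The forecast says forward and back rates have come level, with target 81.8% (80.5% to 83%), B 10.4% (9.8% to 11%) and 81.8% (80.5% to 83%) for the long wait, since “waiting longer changes nothing”. Its target is higher than mine and its B lower.
- The flask gives forward and back rates have come level, target 81.8%, B 10.4%, and 81.8% for the long wait, so the forecast holds on each count.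
- In the flask, half of the turnover of the release of target up to the asked time is done by 0.539 h, far earlier than the 6.0 d of the run. Substrate reads 7.65% at 0.600 d and 7.65% at 60.0 d.
- For the neighbour flask with 6 mol% of free catalyst, the overall constant stays 10.7, and the same pass gives B 4.34% and target 87.4%. The neighbour flask computes to B 4.24% and target 87.5%.

The constants used here are those of an exercise.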